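## Analysis of the target

Compound 29 (CNP0168827.1) is a 2,3-dihydro-1-benzofuran: ring A is the benzene ring (C3a, C4 to C7, C7a) and ring B the dihydrofuran (O1, C2, C3). C2 carries the α-carbon of a methyl acrylate, C3 an acetoxy group, and C5 (para to O1) a 1-(angeloyloxy)ethyl chain. There are three stereocentres: C2 (S) and C3 (S), whose substituents are cis on ring B, and the side-chain carbinol (S), which is insulated from the ring centres by the arene and cannot be set from them. The C3 acetate is benzylic, ortho-related to O1 and anti to C2–H, so acid (ionisation) or base (elimination) aromatises ring B to a benzofuran. The side-chain ester is a para-alkoxybenzylic ester that ionises in acid with loss of configuration, the angelate isomerises to the tiglate under base, heat or radicals, and the acrylate is a Michael acceptor. The difficulty is to place three different esters and three stereocentres on a core whose late intermediates tolerate neither strong acid nor strong base. The plan rests on the fact that ring A is substituted only at C7a (O1), C3a (C3) and C5, while C4, C6 and C7 are CH. Its six carbons divide into three alkyne units: C7a–C7 (an ynol ether), C3a–C4 (a propargylic alkyne) and C5–C6 (a terminal alkyne carrying the finished side chain). The first two are already linked by O1–C2–C3, so C2 and C3 lie outside the ring being formed and can be taken from a threo diol of the chiral pool.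

## Retrosynthetic reasoning

**Acrylate (29 back to 25).** No skeletal bond is cut. The acrylate is the most electrophilic group of 29, so it is unveiled last from the isopropenyl group of 25: allylic oxidation of the methyl group to enal 27, oxidation to acid 28, methylation. The forward steps must oxidise the electron-rich 1,1-disubstituted alkene and not the angelate, and must stay close to neutral.

**Isopropenyl group (25 back to 22).** The C=C bond is traced to the tertiary alcohol of 24, the acetate to diol 23, and the two hydroxyls to the silyl ethers of 22. An alkene on the carbon attached to C2 cannot be carried further back. It would make the ynol ether of 16 an allyl alkynyl ether, which undergoes a [3,3]-sigmatropic shift to a ketene well below room temperature. It would also be attacked in the iodination that gives 21. A 2-silyloxyprop-2-yl group has neither problem and comes from an ester by double methyl addition.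

**Silicon at C7 (22 back to 20).** C7–H is traced to C7–I in 21 and C7–Si in 20. Direct protonolysis of the aryl–silicon bond is not used, because an acid strong enough to protonate the arene would ionise both benzylic C–O bonds (C3 to a benzofuran, the side chain to a racemised or eliminated product). Electrophilic iodine at the silylated carbon, then halogen–metal exchange and protonation, does the same without acid.

**Ring A and ring B (20 back to 16 and 19).** The bonds C3a–C7a, C4–C5 and C6–C7 are cut. Every substituent of ring A sits on a carbon that maps onto an alkyne carbon, the stereocentres are outside the reacting atoms, and the angelate arrives complete on a small fragment. The forward reaction has to couple the tethered diyne 16 with one molecule of 19 in one orientation; the silyl group on the ynol terminus is there for that.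

**Ester 19 (back to 17 and 18).** The ester C–O bond is cut. Acylation with 18 is done on the small carbinol 17, where Z/E integrity is easiest to secure.

**Propargylic alkyne (16 back to 14).** The C3a–C4 bond is cut: the terminal carbon is added to the lactol carbon of 14 by a diazo-based one-carbon homologation that gives 15, and 16 is its silyl ether. This comes after the ynol ether, because a terminal alkyne would be metalated and silylated together with the ynol terminus and both ends of the diyne would be blocked. The lactol serves as masked aldehyde and as protection of the tertiary hydroxyl at once.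

**Ynol ether (14 back to 8).** The C≡C–Si unit of 14 comes from the dichlorovinyl ether of 12 by elimination, halogen–metal exchange and C-silylation. The silyl ether on the C3 oxygen (11) is introduced only after the strongly basic etherification, so that it never sits next to an alkoxide. The acetal of 8 is hydrolysed while the oxygen substituent is still the acid-stable dichlorovinyl ether. Passing through lactone 10 distinguishes the C3 hydroxyl of 9 from the anomeric one.

**Vinyl ether (8 back to 6 and 7).** The O1–C7a bond is cut: the alkoxide of 6 adds to the two-carbon unit supplied by 7. Compound 6 has one free hydroxyl, the future O1; all other oxygens are in acetals, so nothing can migrate or compete.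

**Chiral pool (6 back to 1).** Compound 6 is the acetonide of the lactol of lactone 4. Lactone 4 arises from half-ester 2 by double methyl addition to the ester (via 3) and lactonisation, and 2 from the C2-symmetric diester 1 by monohydrolysis. Because of the symmetry it does not matter which ester is hydrolysed. No bond to either stereocentre is broken between 1 and 29.

## Alternatives that were turned down

**Alternative 1:** Ring B is cut at C3a–C3, and the C3 oxygen is joined to the acrylate carboxyl. The substrate is an aryl ether of an α-methylene-γ-butyrolactone whose future C3 is an acetal carbon with a chiral alkoxy group. BF3·OEt2 ionises the acetal and the arene carbon ortho to the ether oxygen attacks the oxocarbenium ion, giving the cis-fused bromo lactone A1.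
- For: a 5,5-fused bicycle can only be cis, so the C2/C3 relationship is built in. The acrylate is carried at its final oxidation level; methanolysis and acetylation would finish ring B. On both points this alternative is stronger than the chosen route.
- Against: the cation sits β to an aryloxy leaving group and next to an exocyclic alkene that a Lewis acid can move into the ring. The auxiliary centre is destroyed on ionisation, so it does not fix the absolute configuration at C2. The bromine must afterwards become an acetyl group, be reduced enantioselectively and angeloylated, on a molecule that already holds a Michael acceptor and a base-sensitive C3 oxygen.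
- In exchange, the chosen strategy delivers the side chain with its stereocentre and ester in place and takes the ring centres from the chiral pool.

**Alternative 2:** Three bonds around the acrylate are cut: O1–C2, the bond from the acrylate α-carbon to the carbonyl carbon, and the lactone C–O bond at C3. The substrate is an ortho-(1-hydroxybuta-2,3-dienyl)phenol with the protected side chain. PdCl2 with CuCl2 under carbon monoxide should add the phenol oxygen to the proximal allene carbon (ring B), insert carbon monoxide into the vinyl–palladium bond and let the C3 hydroxyl capture the acyl–palladium species, giving cis-fused lactone A2; CuCl2 returns zerovalent palladium to divalent palladium.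
- For: it is the most step-economic of the four plans. One carbinol centre relays to C2 because only the cis isomer can lactonise, and the acrylate carbon comes from carbon monoxide, so no allylic oxidation is needed. On step count and oxidation level it is stronger than the chosen route.
- Against: the phenol can also attack the distal allene terminus through a π-allyl complex (six-membered ring). The allenylic, benzylic carbinol ionises easily beside Lewis-acidic chlorides, and CuCl2 chlorinates electron-rich phenols. If oxypalladation is not reversible, the trans isomer is lost. After the cascade the side chain must still be desilylated and angeloylated next to an acrylate.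
- In exchange, the chosen strategy gives an unambiguous ring size, has no diastereoselective step, and never makes the angelate late.

**Alternative 3:** The C2–C3 bond is cut. Ring B is traced to an eight-membered benzodioxocine in which O1 is part of an enol ether and C3 is a benzylic O–CH2 group. tert-Butyllithium with a chiral bis(oxazoline) removes a benzylic proton and the carbanion undergoes a transannular [2,3]-shift onto the enol ether carbon. This forms C2–C3, breaks the allylic C–O bond and gives alcohol A3 with the isopropenyl group and the C3 alkoxide in one step.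
- For: A3 differs from the C3 alcohol corresponding to 25 only in the side-chain protecting group. The ending is therefore the same as in the chosen route, reached without an aryl silane to remove and without a masked isopropenyl group. In steps to the core it is stronger.
- Against: absolute configuration (which enantiotopic proton is removed, and whether the benzylic organolithium keeps its configuration) and relative configuration (a medium-ring transition state) both rest on one step without close analogy. [1,2]-Shift and ortho-lithiation compete, the acid-labile eight-membered enol ether must itself be made, and the angelate is again introduced late.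
- In exchange, the chosen strategy has no stereochemical risk in its key step; its risk is regiochemical and is steered by silicon.

Key step: step 13

Remark on the chemistry: 1 is the commercial acetonide of dimethyl L-tartrate; lactols 5, 9, 12 and 14 are anomeric mixtures, which is of no consequence because the anomeric carbon ends as an alkyne carbon.

## Route

Step 1
Reactants: 1 dimethyl (4R,5R)-2,2-dimethyl-1,3-dioxolane-4,5-dicarboxylate
Product: 2 (4R,5R)-5-(methoxycarbonyl)-2,2-dimethyl-1,3-dioxolane-4-carboxylic acid
Conditions: KOH (1.0 equiv), MeOH, 0 °C to rt; then cold aq. HCl to pH 3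
Reagents that add atoms: potassium hydroxide [K+].[OH-]
Why: Saponification of one of two homotopic esters; the carboxylate formed slows a second hydrolysis, so the half-ester should be the main product. The stereocentres are not touched.

Step 2
Reactants: 2 (4R,5R)-5-(methoxycarbonyl)-2,2-dimethyl-1,3-dioxolane-4-carboxylic acid
Product: 4 (3R,4R)-3,4-dihydroxy-5,5-dimethyloxolan-2-one, via hydroxy acid acetonide 3 (not isolated)
Conditions: MeMgBr (3.5 equiv), THF, 0 °C to rt; then 2 M aq. HCl, 45 °C
Reagents that add atoms: methylmagnesium bromide C[Mg]Br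
Why: Grignard addition: the magnesium carboxylate is inert while the ester takes up two methyl groups. Aqueous acid then removes the acetonide and the tertiary hydroxyl closes the γ-lactone (gem-dimethyl effect); the trans-dioxolane of 3 cannot lactonise before hydrolysis, and both carbinol centres are spectators.

Step 3
Reactants: 4 (3R,4R)-3,4-dihydroxy-5,5-dimethyloxolan-2-one
Product: 6 (3aR,6R,6aR)-2,2,5,5-tetramethyltetrahydrofuro[2,3-d][1,3]dioxol-6-ol, via lactol triol 5 (not isolated)
Conditions: i-Bu2AlH (3.5 equiv), THF, −78 °C; MeOH, aq. potassium sodium tartrate; then Me2C(OMe)2, acetone, TsOH (cat.), rt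
Reagents that add atoms: 2,2-dimethoxypropane COC(C)(C)OC
Why: Lactone-to-lactol reduction, then thermodynamic acetonide formation as in furanose sugars. Only the anomeric hydroxyl can become cis to the neighbouring hydroxyl, so the cis-fused acetonide forms (the new acetal centre is fixed by the ring fusion) and the trans hydroxyl, the future O1, stays free.

Step 4
Reactants: 6 (3aR,6R,6aR)-2,2,5,5-tetramethyltetrahydrofuro[2,3-d][1,3]dioxol-6-ol; 7 trichloroethylene
Product: 8 (3aR,6R,6aR)-6-{[(E)-1,2-dichloroethenyl]oxy}-2,2,5,5-tetramethyltetrahydrofuro[2,3-d][1,3]dioxole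
Conditions: KH (1.3 equiv), THF, 0 °C to rt; then 7 (1.2 equiv), −40 °C to rt
Reagents that add atoms: none
Why: The potassium alkoxide adds to dichloroacetylene generated in situ from 7 (dichlorovinyl ether route to ynol ethers); anti addition gives the (E)-alkene. All other oxygens are in acetals, so no group can migrate to the alkoxide.

Step 5
Reactants: 8 (3aR,6R,6aR)-6-{[(E)-1,2-dichloroethenyl]oxy}-2,2,5,5-tetramethyltetrahydrofuro[2,3-d][1,3]dioxole
Product: 9 (3R,4R)-4-{[(E)-1,2-dichloroethenyl]oxy}-5,5-dimethyloxolane-2,3-diol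
Conditions: CF3CO2H/H2O (4:1), 0 °C
Reagents that add atoms: water O
Why: Acid hydrolysis of the anomeric acetonide. The doubly chlorinated enol ether is electron-poor and should resist protonation under conditions that cleave an acetal, which is why the acid step is placed here and not after the ynol ether exists.

Step 6
Reactants: 9 (3R,4R)-4-{[(E)-1,2-dichloroethenyl]oxy}-5,5-dimethyloxolane-2,3-diol
Product: 10 (3R,4R)-4-{[(E)-1,2-dichloroethenyl]oxy}-3-hydroxy-5,5-dimethyloxolan-2-one
Conditions: Ag2CO3 on diatomaceous earth (3 equiv), toluene, 80 °C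
Reagents that add atoms: none
Why: Silver carbonate oxidation of a lactol to the lactone, selective for the hemiacetal hydroxyl over the neighbouring secondary alcohol and free of glycol cleavage.

Step 7
Reactants: 10 (3R,4R)-4-{[(E)-1,2-dichloroethenyl]oxy}-3-hydroxy-5,5-dimethyloxolan-2-one
Product: 11 (3R,4R)-3-[(tert-butyldimethylsilyl)oxy]-4-{[(E)-1,2-dichloroethenyl]oxy}-5,5-dimethyloxolan-2-one
Conditions: t-BuMe2SiCl (1.3 equiv), imidazole, DMF, rt
Reagents that add atoms: tert-butyldimethylsilyl chloride CC(C)(C)[Si](C)(C)Cl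
Why: Silylation of the only free hydroxyl. The silyl ether is introduced after the basic etherification of step 4, so it never faces a vicinal potassium alkoxide.

Step 8
Reactants: 11 (3R,4R)-3-[(tert-butyldimethylsilyl)oxy]-4-{[(E)-1,2-dichloroethenyl]oxy}-5,5-dimethyloxolan-2-one
Product: 12 (3R,4R)-3-[(tert-butyldimethylsilyl)oxy]-4-{[(E)-1,2-dichloroethenyl]oxy}-5,5-dimethyloxolan-2-ol
Conditions: i-Bu2AlH (1.2 equiv), CH2Cl2, −78 °C; aq. potassium sodium tartrate
Reagents that add atoms: none
Why: Partial reduction of a γ-lactone; the tetrahedral aluminium alkoxide is stable at −78 °C and gives the lactol on work-up. The lactol is the masked aldehyde for the second alkyne.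

Step 9
Reactants: 12 (3R,4R)-3-[(tert-butyldimethylsilyl)oxy]-4-{[(E)-1,2-dichloroethenyl]oxy}-5,5-dimethyloxolan-2-ol
Product: 14 (3R,4R)-3-[(tert-butyldimethylsilyl)oxy]-5,5-dimethyl-4-{[(trimethylsilyl)ethynyl]oxy}oxolan-2-ol, via dilithio alkynyl ether 13 (not isolated)
Conditions: n-BuLi (3.2 equiv), THF, −78 °C; then Me3SiCl (1.2 equiv), −78 to −40 °C; pH 7 buffer
Reagents that add atoms: chlorotrimethylsilane C[Si](C)(C)Cl
Why: The first equivalent forms the lithium lactolate, which protects the latent aldehyde; two more effect dehydrochlorination and chlorine–lithium exchange to the lithium alkynyl ether, whose carbon terminus is silylated in preference to the stabilised lactolate oxygen. The lactolate is the more stable alkoxide, so the neighbouring silyl ether has no reason to migrate.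

Step 10
Reactants: 14 (3R,4R)-3-[(tert-butyldimethylsilyl)oxy]-5,5-dimethyl-4-{[(trimethylsilyl)ethynyl]oxy}oxolan-2-ol
Product: 15 (3R,4S)-4-[(tert-butyldimethylsilyl)oxy]-2-methyl-3-{[(trimethylsilyl)ethynyl]oxy}hex-5-yn-2-ol
Conditions: Me3SiCHN2 (2.4 equiv), n-BuLi (2.3 equiv), THF, −78 °C; then 14, −78 to 0 °C
Reagents that add atoms: trimethylsilyldiazomethane C[Si](C)(C)C=[N+]=[N-]
Why: Colvin rearrangement: the lithiated reagent adds to the aldehyde tautomer of the lactol, Peterson elimination and loss of N2 give an alkylidene carbene, and 1,2-hydrogen shift gives the terminal alkyne while the ring oxygen is released as the tertiary alkoxide. No alcoholic base or fluoride is present, so the C-silyl ynol ether should survive, and the α-silyloxy centre is not epimerised at low temperature.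

Step 11
Reactants: 15 (3R,4S)-4-[(tert-butyldimethylsilyl)oxy]-2-methyl-3-{[(trimethylsilyl)ethynyl]oxy}hex-5-yn-2-ol
Product: 16 (3S,4R)-3-[(tert-butyldimethylsilyl)oxy]-5-methyl-5-[(trimethylsilyl)oxy]-4-{[(trimethylsilyl)ethynyl]oxy}hex-1-yne
Conditions: N-(trimethylsilyl)imidazole (1.5 equiv), CH2Cl2, rt
Reagents that add atoms: N-(trimethylsilyl)imidazole C[Si](C)(C)n1ccnc1
Why: Neutral silylation of the tertiary hydroxyl, which could otherwise add to the neighbouring ynol ether; imidazole is the only by-product.

Step 12
Reactants: 17 (2S)-but-3-yn-2-ol; 18 (2Z)-2-methylbut-2-enoic acid (angelic acid)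
Product: 19 (2S)-but-3-yn-2-yl (2Z)-2-methylbut-2-enoate
Conditions: 18, 2,4,6-trichlorobenzoyl chloride, Et3N, toluene, rt; then 17, DMAP, rt to 60 °C
Reagents that add atoms: none
Why: Yamaguchi esterification through the mixed anhydride, the usual way to acylate with angelic acid without Z-to-E isomerisation; the carbinol centre is not involved.

Step 13
Reactants: 16 (3S,4R)-3-[(tert-butyldimethylsilyl)oxy]-5-methyl-5-[(trimethylsilyl)oxy]-4-{[(trimethylsilyl)ethynyl]oxy}hex-1-yne; 19 (2S)-but-3-yn-2-yl (2Z)-2-methylbut-2-enoate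
Product: 20 (1S)-1-[(2R,3S)-3-[(tert-butyldimethylsilyl)oxy]-7-(trimethylsilyl)-2-{2-[(trimethylsilyl)oxy]propan-2-yl}-2,3-dihydro-1-benzofuran-5-yl]ethyl (2Z)-2-methylbut-2-enoate
Conditions: Cp*RuCl(cod) (10 mol%), 19 (3 equiv), ClCH2CH2Cl, rt; 16 added over 4 h
Reagents that add atoms: none
Why: Loss of cod frees two sites on divalent ruthenium; both alkynes of 16 bind and oxidative cyclisation joins their inner carbons (C3a–C7a), which closes ring B as a five-membered ring and leaves the outer carbons C4–H and C7–SiMe3 on tetravalent ruthenium in a bicyclic ruthenacycle. Alkyne 19 then inserts on the unhindered C4 side, its substituted carbon bonding to C4 (C4–C5) and its CH terminus staying on the metal, and reductive elimination joins that CH carbon to the silylated carbon (C6–C7), closing ring A as the six-membered arene and returning divalent ruthenium. The closest known reactions are the Cp*RuCl(cod)-catalysed couplings of 1,6-diynes bearing one substituted terminus with terminal alkynes, which give the meta isomers, and metal-catalysed [2+2+2] reactions of 1,6-diynes tethered through an ynamide nitrogen or an aryl ynol ether oxygen. No stereocentre is formed: C2, C3 and the carbinol centre of 19 are sp3 spectators and keep their configuration. The selectivity needed is regiochemical (side chain at C5, not C6) and is secured by the Me3Si group on the ynol terminus, next to which only the CH end of 19 fits. Cross-coupling over trimerisation of 19 is favoured by slow addition of 16 to an excess of 19. Room temperature keeps the secondary alkyl ynol ether from retro-ene loss of a ketene and the propargylic ester from acyloxy migration on the metal.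

Step 14
Reactants: 20 (1S)-1-[(2R,3S)-3-[(tert-butyldimethylsilyl)oxy]-7-(trimethylsilyl)-2-{2-[(trimethylsilyl)oxy]propan-2-yl}-2,3-dihydro-1-benzofuran-5-yl]ethyl (2Z)-2-methylbut-2-enoate
Product: 21 (1S)-1-[(2R,3S)-3-[(tert-butyldimethylsilyl)oxy]-7-iodo-2-{2-[(trimethylsilyl)oxy]propan-2-yl}-2,3-dihydro-1-benzofuran-5-yl]ethyl (2Z)-2-methylbut-2-enoate
Conditions: ICl (1.1 equiv), K2CO3 (solid), CH2Cl2, −78 °C; aq. Na2S2O3
Reagents that add atoms: iodine monochloride ClI
Why: ipso-Iododesilylation: C7 is ortho to the ring oxygen and the β-silyl effect directs the electrophile to the silylated carbon. No Brønsted acid is produced, so the benzylic C–O bonds are not ionised, and the only alkene present is the electron-poor angelate.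

Step 15
Reactants: 21 (1S)-1-[(2R,3S)-3-[(tert-butyldimethylsilyl)oxy]-7-iodo-2-{2-[(trimethylsilyl)oxy]propan-2-yl}-2,3-dihydro-1-benzofuran-5-yl]ethyl (2Z)-2-methylbut-2-enoate
Product: 22 (1S)-1-[(2R,3S)-3-[(tert-butyldimethylsilyl)oxy]-2-{2-[(trimethylsilyl)oxy]propan-2-yl}-2,3-dihydro-1-benzofuran-5-yl]ethyl (2Z)-2-methylbut-2-enoate
Conditions: i-PrMgCl·LiCl (1.2 equiv), THF, −30 °C; then MeOH
Reagents that add atoms: none
Why: Iodine–magnesium exchange at an aryl iodide ortho to an ether oxygen, then protonation. The hindered conjugated ester and the silyl ethers tolerate the reagent at this temperature, and no radical is involved that could isomerise the angelate.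

Step 16
Reactants: 22 (1S)-1-[(2R,3S)-3-[(tert-butyldimethylsilyl)oxy]-2-{2-[(trimethylsilyl)oxy]propan-2-yl}-2,3-dihydro-1-benzofuran-5-yl]ethyl (2Z)-2-methylbut-2-enoate
Product: 23 (1S)-1-[(2R,3S)-3-hydroxy-2-(2-hydroxypropan-2-yl)-2,3-dihydro-1-benzofuran-5-yl]ethyl (2Z)-2-methylbut-2-enoate
Conditions: Bu4NF (3 equiv), AcOH (3 equiv), THF, 0 °C to rt
Reagents that add atoms: none
Why: Buffered fluoride cleaves both silyl ethers; the buffer keeps the medium from hydrolysing or isomerising the angelate.

Step 17
Reactants: 23 (1S)-1-[(2R,3S)-3-hydroxy-2-(2-hydroxypropan-2-yl)-2,3-dihydro-1-benzofuran-5-yl]ethyl (2Z)-2-methylbut-2-enoate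
Product: 24 (1S)-1-[(2R,3S)-3-(acetyloxy)-2-(2-hydroxypropan-2-yl)-2,3-dihydro-1-benzofuran-5-yl]ethyl (2Z)-2-methylbut-2-enoate
Conditions: Ac2O (1.5 equiv), pyridine, DMAP (5 mol%), CH2Cl2, 0 °C
Reagents that add atoms: acetic anhydride CC(=O)OC(C)=O
Why: Acylation of the secondary benzylic alcohol; the tertiary alcohol does not react under these conditions.

Step 18
Reactants: 24 (1S)-1-[(2R,3S)-3-(acetyloxy)-2-(2-hydroxypropan-2-yl)-2,3-dihydro-1-benzofuran-5-yl]ethyl (2Z)-2-methylbut-2-enoate
Product: 25 (1S)-1-[(2S,3S)-3-(acetyloxy)-2-(prop-1-en-2-yl)-2,3-dihydro-1-benzofuran-5-yl]ethyl (2Z)-2-methylbut-2-enoate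
Conditions: Burgess reagent (MeO2CN−SO2N+Et3, 2 equiv), toluene, 60 °C
Reagents that add atoms: none
Why: syn-Elimination of the tertiary sulfamate under neutral conditions. Six methyl hydrogens compete with one hindered C2–H whose loss would give a tetrasubstituted enol ether, so the isopropenyl group should form; the benzylic esters are spared.

Step 19
Reactants: 25 (1S)-1-[(2S,3S)-3-(acetyloxy)-2-(prop-1-en-2-yl)-2,3-dihydro-1-benzofuran-5-yl]ethyl (2Z)-2-methylbut-2-enoate
Product: 27 (1S)-1-[(2S,3S)-3-(acetyloxy)-2-(3-oxoprop-1-en-2-yl)-2,3-dihydro-1-benzofuran-5-yl]ethyl (2Z)-2-methylbut-2-enoate, via allylic alcohol 26 (not isolated)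
Conditions: SeO2 (0.5 equiv), t-BuOOH (3 equiv), CH2Cl2, rt; then MnO2, CH2Cl2, rt
Reagents that add atoms: tert-butyl hydroperoxide CC(C)(C)OO
Why: Riley oxidation (ene reaction, then [2,3]-shift) at the methyl group of the electron-rich 1,1-disubstituted alkene; methyl is preferred over the allylic methine, and the conjugated angelate alkene is too electron-poor to react. MnO2 converges alcohol 26 on the enal.

Step 20
Reactants: 27 (1S)-1-[(2S,3S)-3-(acetyloxy)-2-(3-oxoprop-1-en-2-yl)-2,3-dihydro-1-benzofuran-5-yl]ethyl (2Z)-2-methylbut-2-enoate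
Product: 28 2-[(2S,3S)-3-(acetyloxy)-5-[(1S)-1-{[(2Z)-2-methylbut-2-enoyl]oxy}ethyl]-2,3-dihydro-1-benzofuran-2-yl]prop-2-enoic acid
Conditions: NaClO2, NaH2PO4, 2-methylbut-2-ene, t-BuOH/H2O, 0 °C to rt
Reagents that add atoms: sodium chlorite [Na+].[O-]Cl=O
Why: Pinnick oxidation of a conjugated aldehyde in a weakly acidic buffer; the alkene scavenger removes HOCl, so the esters and the electron-rich arene are not affected.

Step 21
Reactants: 28 2-[(2S,3S)-3-(acetyloxy)-5-[(1S)-1-{[(2Z)-2-methylbut-2-enoyl]oxy}ethyl]-2,3-dihydro-1-benzofuran-2-yl]prop-2-enoic acid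
Product: 29 methyl 2-[(2S,3S)-3-(acetyloxy)-5-[(1S)-1-{[(2Z)-2-methylbut-2-enoyl]oxy}ethyl]-2,3-dihydro-1-benzofuran-2-yl]prop-2-enoate
Conditions: Me3SiCHN2 (1.1 equiv), MeOH/toluene, 0 °C
Reagents that add atoms: trimethylsilyldiazomethane C[Si](C)(C)C=[N+]=[N-]
Why: Methylation of the carboxylic acid without base, which matters because C2–H is γ to the acrylate carbonyl and the C3 acetate is a β-leaving group.

## Compound list

1 | dimethyl (4R,5R)-2,2-dimethyl-1,3-dioxolane-4,5-dicarboxylate | COC(=O)[C@@H]1OC(C)(C)O[C@H]1C(=O)OC | starting material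
2 | (4R,5R)-5-(methoxycarbonyl)-2,2-dimethyl-1,3-dioxolane-4-carboxylic acid | COC(=O)[C@@H]1OC(C)(C)O[C@H]1C(=O)O | intermediate
3 | (4R,5R)-5-(2-hydroxypropan-2-yl)-2,2-dimethyl-1,3-dioxolane-4-carboxylic acid | CC(C)(O)[C@@H]1OC(C)(C)O[C@H]1C(=O)O | intermediate, not isolated
4 | (3R,4R)-3,4-dihydroxy-5,5-dimethyloxolan-2-one | CC1(C)OC(=O)[C@H](O)[C@H]1O | intermediate
5 | (3R,4R)-5,5-dimethyloxolane-2,3,4-triol | CC1(C)OC(O)[C@H](O)[C@H]1O | intermediate, not isolated
6 | (3aR,6R,6aR)-2,2,5,5-tetramethyltetrahydrofuro[2,3-d][1,3]dioxol-6-ol | CC1(C)O[C@@H]2OC(C)(C)O[C@@H]2[C@H]1O | intermediate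
7 | trichloroethylene | ClC=C(Cl)Cl | starting material
8 | (3aR,6R,6aR)-6-{[(E)-1,2-dichloroethenyl]oxy}-2,2,5,5-tetramethyltetrahydrofuro[2,3-d][1,3]dioxole | CC1(C)O[C@@H]2OC(C)(C)O[C@@H]2[C@H]1O/C(Cl)=C\Cl | intermediate
9 | (3R,4R)-4-{[(E)-1,2-dichloroethenyl]oxy}-5,5-dimethyloxolane-2,3-diol | CC1(C)OC(O)[C@H](O)[C@H]1O/C(Cl)=C\Cl | intermediate
10 | (3R,4R)-4-{[(E)-1,2-dichloroethenyl]oxy}-3-hydroxy-5,5-dimethyloxolan-2-one | CC1(C)OC(=O)[C@H](O)[C@H]1O/C(Cl)=C\Cl | intermediate
11 | (3R,4R)-3-[(tert-butyldimethylsilyl)oxy]-4-{[(E)-1,2-dichloroethenyl]oxy}-5,5-dimethyloxolan-2-one | CC1(C)OC(=O)[C@H](O[Si](C)(C)C(C)(C)C)[C@H]1O/C(Cl)=C\Cl | intermediate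
12 | (3R,4R)-3-[(tert-butyldimethylsilyl)oxy]-4-{[(E)-1,2-dichloroethenyl]oxy}-5,5-dimethyloxolan-2-ol | CC1(C)OC(O)[C@H](O[Si](C)(C)C(C)(C)C)[C@H]1O/C(Cl)=C\Cl | intermediate
13 | dilithium salt (lactolate and acetylide) of (3R,4R)-3-[(tert-butyldimethylsilyl)oxy]-4-(ethynyloxy)-5,5-dimethyloxolan-2-ol | [Li+].[Li+].CC1(C)OC([O-])[C@H](O[Si](C)(C)C(C)(C)C)[C@H]1OC#[C-] | intermediate, not isolated
14 | (3R,4R)-3-[(tert-butyldimethylsilyl)oxy]-5,5-dimethyl-4-{[(trimethylsilyl)ethynyl]oxy}oxolan-2-ol | CC1(C)OC(O)[C@H](O[Si](C)(C)C(C)(C)C)[C@H]1OC#C[Si](C)(C)C | intermediate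
15 | (3R,4S)-4-[(tert-butyldimethylsilyl)oxy]-2-methyl-3-{[(trimethylsilyl)ethynyl]oxy}hex-5-yn-2-ol | C#C[C@H](O[Si](C)(C)C(C)(C)C)[C@@H](OC#C[Si](C)(C)C)C(C)(C)O | intermediate
16 | (3S,4R)-3-[(tert-butyldimethylsilyl)oxy]-5-methyl-5-[(trimethylsilyl)oxy]-4-{[(trimethylsilyl)ethynyl]oxy}hex-1-yne | C#C[C@H](O[Si](C)(C)C(C)(C)C)[C@@H](OC#C[Si](C)(C)C)C(C)(C)O[Si](C)(C)C | intermediate
17 | (2S)-but-3-yn-2-ol | C#C[C@H](C)O | starting material
18 | (2Z)-2-methylbut-2-enoic acid (angelic acid) | C/C=C(/C)C(=O)O | starting material
19 | (2S)-but-3-yn-2-yl (2Z)-2-methylbut-2-enoate | C#C[C@H](C)OC(=O)/C(C)=C\C | intermediate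
20 | (1S)-1-[(2R,3S)-3-[(tert-butyldimethylsilyl)oxy]-7-(trimethylsilyl)-2-{2-[(trimethylsilyl)oxy]propan-2-yl}-2,3-dihydro-1-benzofuran-5-yl]ethyl (2Z)-2-methylbut-2-enoate | C/C=C(/C)C(=O)O[C@@H](C)c1cc([Si](C)(C)C)c2O[C@@H](C(C)(C)O[Si](C)(C)C)[C@@H](O[Si](C)(C)C(C)(C)C)c2c1 | intermediate
21 | (1S)-1-[(2R,3S)-3-[(tert-butyldimethylsilyl)oxy]-7-iodo-2-{2-[(trimethylsilyl)oxy]propan-2-yl}-2,3-dihydro-1-benzofuran-5-yl]ethyl (2Z)-2-methylbut-2-enoate | C/C=C(/C)C(=O)O[C@@H](C)c1cc(I)c2O[C@@H](C(C)(C)O[Si](C)(C)C)[C@@H](O[Si](C)(C)C(C)(C)C)c2c1 | intermediate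
22 | (1S)-1-[(2R,3S)-3-[(tert-butyldimethylsilyl)oxy]-2-{2-[(trimethylsilyl)oxy]propan-2-yl}-2,3-dihydro-1-benzofuran-5-yl]ethyl (2Z)-2-methylbut-2-enoate | C/C=C(/C)C(=O)O[C@@H](C)c1ccc2O[C@@H](C(C)(C)O[Si](C)(C)C)[C@@H](O[Si](C)(C)C(C)(C)C)c2c1 | intermediate
23 | (1S)-1-[(2R,3S)-3-hydroxy-2-(2-hydroxypropan-2-yl)-2,3-dihydro-1-benzofuran-5-yl]ethyl (2Z)-2-methylbut-2-enoate | C/C=C(/C)C(=O)O[C@@H](C)c1ccc2O[C@@H](C(C)(C)O)[C@@H](O)c2c1 | intermediate
24 | (1S)-1-[(2R,3S)-3-(acetyloxy)-2-(2-hydroxypropan-2-yl)-2,3-dihydro-1-benzofuran-5-yl]ethyl (2Z)-2-methylbut-2-enoate | C/C=C(/C)C(=O)O[C@@H](C)c1ccc2O[C@@H](C(C)(C)O)[C@@H](OC(C)=O)c2c1 | intermediate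
25 | (1S)-1-[(2S,3S)-3-(acetyloxy)-2-(prop-1-en-2-yl)-2,3-dihydro-1-benzofuran-5-yl]ethyl (2Z)-2-methylbut-2-enoate | C/C=C(/C)C(=O)O[C@@H](C)c1ccc2O[C@@H](C(C)=C)[C@@H](OC(C)=O)c2c1 | intermediate
26 | (1S)-1-[(2S,3S)-3-(acetyloxy)-2-(3-hydroxyprop-1-en-2-yl)-2,3-dihydro-1-benzofuran-5-yl]ethyl (2Z)-2-methylbut-2-enoate | C/C=C(/C)C(=O)O[C@@H](C)c1ccc2O[C@@H](C(=C)CO)[C@@H](OC(C)=O)c2c1 | intermediate, not isolated
27 | (1S)-1-[(2S,3S)-3-(acetyloxy)-2-(3-oxoprop-1-en-2-yl)-2,3-dihydro-1-benzofuran-5-yl]ethyl (2Z)-2-methylbut-2-enoate | C/C=C(/C)C(=O)O[C@@H](C)c1ccc2O[C@@H](C(=C)C=O)[C@@H](OC(C)=O)c2c1 | intermediate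
28 | 2-[(2S,3S)-3-(acetyloxy)-5-[(1S)-1-{[(2Z)-2-methylbut-2-enoyl]oxy}ethyl]-2,3-dihydro-1-benzofuran-2-yl]prop-2-enoic acid | C/C=C(/C)C(=O)O[C@@H](C)c1ccc2O[C@@H](C(=C)C(=O)O)[C@@H](OC(C)=O)c2c1 | intermediate
29 | methyl 2-[(2S,3S)-3-(acetyloxy)-5-[(1S)-1-{[(2Z)-2-methylbut-2-enoyl]oxy}ethyl]-2,3-dihydro-1-benzofuran-2-yl]prop-2-enoate | C=C(C(=O)OC)[C@@H]1Oc2ccc([C@H](C)OC(=O)/C(C)=C\C)cc2[C@@H]1OC(C)=O | target

## Step count and least certain steps

Total: 21 steps. Longest linear sequence: 20 steps (1 to 29 through steps 1 to 11 and 13 to 21); step 12 is the one-step branch to 19.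

**Step 13 (key step).** The most likely failure is a slow oxidative cyclisation at the silylated, electron-rich ynol ether alkyne, which leaves the catalyst free to trimerise 19. The propargylic ester of 19 may also be diverted on ruthenium by acyloxy migration to a vinyl carbene. A third failure is partial loss of regiocontrol if insertion also occurs on the silylated side. The fallback sets out from 16 and uses the free carbinol 17 in place of 19 (Cp*RuCl(cod), ClCH2CH2Cl, rt). Alkyne 17 has no acyloxy group to migrate and is smaller. This should give (1S)-1-[(2R,3S)-3-[(tert-butyldimethylsilyl)oxy]-7-(trimethylsilyl)-2-{2-[(trimethylsilyl)oxy]propan-2-yl}-2,3-dihydro-1-benzofuran-5-yl]ethan-1-ol F1, which is esterified with 18 under Yamaguchi conditions and comes back to the route at 20.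

**Step 9.** The lithium lactolate may open to the alkoxy aldehyde and take up butyllithium, or be silylated on oxygen so that the latent aldehyde is blocked; either process removes the handle for the second alkyne. The fallback sets out from lactone 11 and carries that carbon as a primary alkoxide. LiBH4 (THF, 0 °C) should give (2S,3R)-2-[(tert-butyldimethylsilyl)oxy]-3-{[(E)-1,2-dichloroethenyl]oxy}-4-methylpentane-1,4-diol F2. n-BuLi (4.3 equiv) and then excess Me3SiCl should give the trisilylated ynol ether (2S,3R)-2-[(tert-butyldimethylsilyl)oxy]-4-methyl-1,4-bis[(trimethylsilyl)oxy]-3-{[(trimethylsilyl)ethynyl]oxy}pentane F3. Brief methanolysis (K2CO3 cat., MeOH, −20 °C) removes only the primary trimethylsilyl ether and gives (2S,3R)-2-[(tert-butyldimethylsilyl)oxy]-4-methyl-4-[(trimethylsilyl)oxy]-3-{[(trimethylsilyl)ethynyl]oxy}pentan-1-ol F4. Dess–Martin periodinane with NaHCO3 gives (2R,3R)-2-[(tert-butyldimethylsilyl)oxy]-4-methyl-4-[(trimethylsilyl)oxy]-3-{[(trimethylsilyl)ethynyl]oxy}pentanal F5. The Colvin rearrangement of this free aldehyde comes back to the route at 16, bypassing steps 8 to 11.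

**Step 18.** Proton loss may occur toward C2 (giving the enol ether), or the tertiary sulfamate may ionise with participation of the cis acetate and transfer of the acetyl group. The fallback sets out from 22 and dehydrates before the acetate is present. Pyridinium p-toluenesulfonate (cat.) in MeOH at 0 °C removes only the tertiary trimethylsilyl ether and gives (1S)-1-[(2R,3S)-3-[(tert-butyldimethylsilyl)oxy]-2-(2-hydroxypropan-2-yl)-2,3-dihydro-1-benzofuran-5-yl]ethyl (2Z)-2-methylbut-2-enoate F6. Burgess reagent gives (1S)-1-[(2S,3S)-3-[(tert-butyldimethylsilyl)oxy]-2-(prop-1-en-2-yl)-2,3-dihydro-1-benzofuran-5-yl]ethyl (2Z)-2-methylbut-2-enoate F7. Bu4NF/AcOH gives (1S)-1-[(2S,3S)-3-hydroxy-2-(prop-1-en-2-yl)-2,3-dihydro-1-benzofuran-5-yl]ethyl (2Z)-2-methylbut-2-enoate F8. Acetylation (Ac2O, pyridine) comes back to the route at 25.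

**Step 19.** The selenium-mediated oxidation may stop at mixtures, attack the allylic methyl groups of the angelate on prolonged reaction, or ionise a benzylic ester through the selenous acid formed. The fallback sets out from 25 and uses a Schenck ene reaction with singlet oxygen (O2, tetraphenylporphyrin, visible light, CH2Cl2). The electron-rich 1,1-disubstituted alkene should react and the angelate should not. The product is (1S)-1-[(2S,3S)-3-(acetyloxy)-2-(3-hydroperoxyprop-1-en-2-yl)-2,3-dihydro-1-benzofuran-5-yl]ethyl (2Z)-2-methylbut-2-enoate F9. Dehydration of the hydroperoxide with Ac2O and pyridine (Kornblum–DeLaMare type) comes back to the route at 27.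

## Further compounds

F1 | step 13 | (1S)-1-[(2R,3S)-3-[(tert-butyldimethylsilyl)oxy]-7-(trimethylsilyl)-2-{2-[(trimethylsilyl)oxy]propan-2-yl}-2,3-dihydro-1-benzofuran-5-yl]ethan-1-ol | C[C@H](O)c1cc([Si](C)(C)C)c2O[C@@H](C(C)(C)O[Si](C)(C)C)[C@@H](O[Si](C)(C)C(C)(C)C)c2c1
F2 | step 9 | (2S,3R)-2-[(tert-butyldimethylsilyl)oxy]-3-{[(E)-1,2-dichloroethenyl]oxy}-4-methylpentane-1,4-diol | OC[C@H](O[Si](C)(C)C(C)(C)C)[C@@H](O/C(Cl)=C\Cl)C(C)(C)O
F3 | step 9 | (2S,3R)-2-[(tert-butyldimethylsilyl)oxy]-4-methyl-1,4-bis[(trimethylsilyl)oxy]-3-{[(trimethylsilyl)ethynyl]oxy}pentane | C[Si](C)(C)OC[C@H](O[Si](C)(C)C(C)(C)C)[C@@H](OC#C[Si](C)(C)C)C(C)(C)O[Si](C)(C)C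
F4 | step 9 | (2S,3R)-2-[(tert-butyldimethylsilyl)oxy]-4-methyl-4-[(trimethylsilyl)oxy]-3-{[(trimethylsilyl)ethynyl]oxy}pentan-1-ol | OC[C@H](O[Si](C)(C)C(C)(C)C)[C@@H](OC#C[Si](C)(C)C)C(C)(C)O[Si](C)(C)C
F5 | step 9 | (2R,3R)-2-[(tert-butyldimethylsilyl)oxy]-4-methyl-4-[(trimethylsilyl)oxy]-3-{[(trimethylsilyl)ethynyl]oxy}pentanal | O=C[C@H](O[Si](C)(C)C(C)(C)C)[C@@H](OC#C[Si](C)(C)C)C(C)(C)O[Si](C)(C)C
F6 | step 18 | (1S)-1-[(2R,3S)-3-[(tert-butyldimethylsilyl)oxy]-2-(2-hydroxypropan-2-yl)-2,3-dihydro-1-benzofuran-5-yl]ethyl (2Z)-2-methylbut-2-enoate | C/C=C(/C)C(=O)O[C@@H](C)c1ccc2O[C@@H](C(C)(C)O)[C@@H](O[Si](C)(C)C(C)(C)C)c2c1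
F7 | step 18 | (1S)-1-[(2S,3S)-3-[(tert-butyldimethylsilyl)oxy]-2-(prop-1-en-2-yl)-2,3-dihydro-1-benzofuran-5-yl]ethyl (2Z)-2-methylbut-2-enoate | C/C=C(/C)C(=O)O[C@@H](C)c1ccc2O[C@@H](C(C)=C)[C@@H](O[Si](C)(C)C(C)(C)C)c2c1
F8 | step 18 | (1S)-1-[(2S,3S)-3-hydroxy-2-(prop-1-en-2-yl)-2,3-dihydro-1-benzofuran-5-yl]ethyl (2Z)-2-methylbut-2-enoate | C/C=C(/C)C(=O)O[C@@H](C)c1ccc2O[C@@H](C(C)=C)[C@@H](O)c2c1
F9 | step 19 | (1S)-1-[(2S,3S)-3-(acetyloxy)-2-(3-hydroperoxyprop-1-en-2-yl)-2,3-dihydro-1-benzofuran-5-yl]ethyl (2Z)-2-methylbut-2-enoate | C/C=C(/C)C(=O)O[C@@H](C)c1ccc2O[C@@H](C(=C)COO)[C@@H](OC(C)=O)c2c1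
A1 | alternative 1 | cis-fused 3-methylidene-3a,8b-dihydrofuro[3,2-b][1]benzofuran-2(3H)-one with bromine para to the aryl ether oxygen, ring-fusion carbons configured as C2 and C3 of 29 | C=C1[C@@H]2Oc3ccc(Br)cc3[C@@H]2OC1=O
A2 | alternative 2 | cis-fused 3-methylidene-3a,8b-dihydrofuro[3,2-b][1]benzofuran-2(3H)-one with a (1S)-1-[(tert-butyldimethylsilyl)oxy]ethyl group para to the aryl ether oxygen | C=C1[C@@H]2Oc3ccc([C@H](C)O[Si](C)(C)C(C)(C)C)cc3[C@@H]2OC1=O
A3 | alternative 3 | (2S,3S)-5-{(1S)-1-[(tert-butyldimethylsilyl)oxy]ethyl}-2-(prop-1-en-2-yl)-2,3-dihydro-1-benzofuran-3-ol | C=C(C)[C@@H]1Oc2ccc([C@H](C)O[Si](C)(C)C(C)(C)C)cc2[C@@H]1O
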